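**Retrosynthetic overview**

1. Ring A is bought as phloracetophenone 1 (masked at O-4 as 2). The C6–geranyl bond is cut back to geranyl bromide 3 and made first (2 + 3 → 4), while ring A is still symmetric, so only one C-geranyl isomer can form. Ring B is bought as aldehyde 5.
2. Chalcone 6 ⇐ 4 + 5 (Claisen–Schmidt), the open-chain C6–C3–C6 precursor.
3. Key disconnection, O1–C2 of ring C: enantio- and regioselective intramolecular oxa-Michael addition of the unhindered 6'-OH of 6 (the chalcone isomerase reaction run with a chiral organocatalyst) gives (2S)-flavanone 7, locked in the same flask as silyl enol ether 8.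
4. C3–OH: anti oxygenation of the enol double bond of 8 (the flavanone 3-hydroxylase reaction done as a Rubottom oxidation, via 9 and 10), then acid unmasking to 11.
5. Ring order: rings A and B are preformed benzenes; ring C is the only ring built and is closed in step 4.

Assumption: 3 and 5 are bought as such; the target is read from the SMILES as the (2R,3R)-trans-dihydroflavonol with a (2E)-geranyl group at C6 (geranyl = (2E)-3,7-dimethylocta-2,6-dien-1-yl).

**Route**

Step 1
Reactants: 1 2',4',6'-trihydroxyacetophenone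
Product: 2 1-[2,6-dihydroxy-4-(methoxymethoxy)phenyl]ethanone
Conditions: MOMCl (1.05 equiv), i-Pr2NEt (1.2 equiv), THF/CH2Cl2, −10 → 0 °C
Reagents that add atoms: chloromethyl methyl ether (MOMCl), COCCl
Why: Williamson-type O-alkylation (acetal formation) at the 4-OH, which is the most acidic hydroxyl and the only one not hydrogen-bonded to the acetyl C=O, so one equivalent caps it and leaves a symmetric 2,6-diol.

Step 2
Reactants: 2 1-[2,6-dihydroxy-4-(methoxymethoxy)phenyl]ethanone; 3 geranyl bromide [(2E)-1-bromo-3,7-dimethylocta-2,6-diene]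
Product: 4 1-[3-geranyl-2,6-dihydroxy-4-(methoxymethoxy)phenyl]ethanone
Conditions: DBU (1.1 equiv), THF, 0 °C → rt
Reagents that add atoms: none
Why: C-alkylation of an ambident acylphloroglucinol phenoxide (SN2 on the allylic bromide, the laboratory counterpart of aromatic prenyl transfer); C3 and C5 are equivalent so only one mono-C-geranyl product exists, and direct displacement keeps the 2E geometry.

Step 3
Reactants: 4 1-[3-geranyl-2,6-dihydroxy-4-(methoxymethoxy)phenyl]ethanone; 5 4-(methoxymethoxy)benzaldehyde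
Product: 6 (2E)-1-[3-geranyl-2,6-dihydroxy-4-(methoxymethoxy)phenyl]-3-[4-(methoxymethoxy)phenyl]prop-2-en-1-one
Conditions: KOH (50% aq., 15 equiv), EtOH, 0 °C → rt, 36 h; then cold 1 M HCl to pH 5; crystallise, use promptly
Reagents that add atoms: none
Why: Claisen–Schmidt condensation (crossed aldol, E1cB dehydration) in which only the methyl ketone can enolise and the E-enone is the thermodynamic product; in strong base the product rests as the open-chain phenoxide, so ring C does not close prematurely, and MOM ethers and isolated alkenes are inert.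

Step 4
Reactants: 6 (2E)-1-[3-geranyl-2,6-dihydroxy-4-(methoxymethoxy)phenyl]-3-[4-(methoxymethoxy)phenyl]prop-2-en-1-one
Product: 8 (2S)-6-geranyl-7-(methoxymethoxy)-2-[4-(methoxymethoxy)phenyl]-4,5-bis(triethylsilyloxy)-2H-chromene, via (2S)-flavanone 7 (not isolated)
Conditions: quinidine-derived 3,5-bis(trifluoromethyl)phenyl squaramide (10 mol %), toluene/CH2Cl2, −30 °C, 24–48 h; then Et3N (5 equiv), TESOTf (2.5 equiv), −78 → 0 °C; pentane, filter, evaporate (crude 8 used directly)
Reagents that add atoms: triethylsilyl trifluoromethanesulfonate (TESOTf), CC[Si](CC)(CC)OS(=O)(=O)C(F)(F)F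
Why: Proposed new method: a 6-endo intramolecular oxa-Michael addition (chalcone–flavanone isomerisation) under bifunctional catalysis, in which the squaramide N–H groups bind the enone carbonyl and the quinuclidine deprotonates the attacking phenol inside a chiral ion pair, so C2 is set as S by face-selective C–O bond formation; the geranyl-flanked 2'-OH is the more hindered nucleophile and holds the buttressed hydrogen bond to C=O, so the free 6'-OH should close the ring and place geranyl at C6; 5-hydroxyflavanones lie far on the cyclic side, so the retro-reaction is slow at −30 °C, and soft enolisation with Et3N/TESOTf (no free enolate, hence no E1cB ring opening) converts 7 into the bis-silyl enol ether 8, which can no longer ring-open, locking both C2 and the regiochemistry; the closest known reaction types are cinchona thiourea- or squaramide-catalysed oxa-Michael cyclisations of phenols onto activated alkylidene β-ketoesters (to flavanones) and onto tethered enones (to chromans), and amine/silyl triflate enol ether formation.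

Step 5
Reactants: 8 (2S)-6-geranyl-7-(methoxymethoxy)-2-[4-(methoxymethoxy)phenyl]-4,5-bis(triethylsilyloxy)-2H-chromene
Product: 11 Bonnaniol [(2R,3R)-6-geranyl-3,5,7-trihydroxy-2-(4-hydroxyphenyl)-2,3-dihydro-4H-chromen-4-one], via silyloxy epoxide 9 (not isolated), via bis-MOM dihydroflavonol 10 (not isolated)
Conditions: DMDO (1.0 equiv, titrated, acetone), CH2Cl2, −78 °C, 15 min; evaporate cold; then HCl (3 M) in MeOH, 45 °C, 1–2 h
Reagents that add atoms: dimethyldioxirane (DMDO), CC1(C)OO1
Why: Rubottom oxidation, in which the electron-rich silyl enol ether is epoxidised far faster than the two trisubstituted alkenes at −78 °C and on the face anti to the C2 aryl group, so the new C3–O bond is trans to the aryl (3R, with C2 untouched); acidic methanolysis then opens the silyloxy epoxide to the α-hydroxy ketone and removes the silyl and MOM groups by acetal exchange, and because 2,3-trans is also the thermodynamic isomer the acid stage cannot erode it.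

**Compound list**

1 | 2',4',6'-trihydroxyacetophenone | CC(=O)c1c(O)cc(O)cc1O | starting material
2 | 1-[2,6-dihydroxy-4-(methoxymethoxy)phenyl]ethanone | CC(=O)c1c(O)cc(OCOC)cc1O | intermediate
3 | geranyl bromide, (2E)-1-bromo-3,7-dimethylocta-2,6-diene | CC(C)=CCC/C(C)=C/CBr | starting material
4 | 1-{3-[(2E)-3,7-dimethylocta-2,6-dien-1-yl]-2,6-dihydroxy-4-(methoxymethoxy)phenyl}ethanone | CC(C)=CCC/C(C)=C/Cc1c(OCOC)cc(O)c(C(C)=O)c1O | intermediate
5 | 4-(methoxymethoxy)benzaldehyde | COCOc1ccc(C=O)cc1 | starting material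
6 | (2E)-1-{3-[(2E)-3,7-dimethylocta-2,6-dien-1-yl]-2,6-dihydroxy-4-(methoxymethoxy)phenyl}-3-[4-(methoxymethoxy)phenyl]prop-2-en-1-one | CC(C)=CCC/C(C)=C/Cc1c(OCOC)cc(O)c(C(=O)/C=C/c2ccc(OCOC)cc2)c1O | intermediate
7 | (2S)-6-[(2E)-3,7-dimethylocta-2,6-dien-1-yl]-5-hydroxy-7-(methoxymethoxy)-2-[4-(methoxymethoxy)phenyl]-2,3-dihydro-4H-chromen-4-one | CC(C)=CCC/C(C)=C/Cc1c(OCOC)cc2c(c1O)C(=O)C[C@@H](c1ccc(OCOC)cc1)O2 | intermediate
8 | (2S)-6-[(2E)-3,7-dimethylocta-2,6-dien-1-yl]-7-(methoxymethoxy)-2-[4-(methoxymethoxy)phenyl]-4,5-bis(triethylsilyloxy)-2H-chromene | CC(C)=CCC/C(C)=C/Cc1c(OCOC)cc2c(c1O[Si](CC)(CC)CC)C(O[Si](CC)(CC)CC)=C[C@@H](c1ccc(OCOC)cc1)O2 | intermediate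
9 | (2R,3R,4R)-3,4-epoxy-6-geranyl-7-(methoxymethoxy)-2-[4-(methoxymethoxy)phenyl]-4,5-bis(triethylsilyloxy)chromane (flavan numbering; oxirane oxygen anti to the 2-aryl group) | CC(C)=CCC/C(C)=C/Cc1c(OCOC)cc2c(c1O[Si](CC)(CC)CC)[C@]3(O[Si](CC)(CC)CC)O[C@@H]3[C@@H](c1ccc(OCOC)cc1)O2 | intermediate
10 | (2R,3R)-6-[(2E)-3,7-dimethylocta-2,6-dien-1-yl]-3,5-dihydroxy-7-(methoxymethoxy)-2-[4-(methoxymethoxy)phenyl]-2,3-dihydro-4H-chromen-4-one | CC(C)=CCC/C(C)=C/Cc1c(OCOC)cc2c(c1O)C(=O)[C@H](O)[C@@H](c1ccc(OCOC)cc1)O2 | intermediate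
11 | Bonnaniol, (2R,3R)-6-[(2E)-3,7-dimethylocta-2,6-dien-1-yl]-3,5,7-trihydroxy-2-(4-hydroxyphenyl)-2,3-dihydro-4H-chromen-4-one | CC(C)=CCC/C(C)=C/Cc1c(O)cc2c(c1O)C(=O)[C@H](O)[C@@H](c1ccc(O)cc1)O2 | target

**Step count and risks**

Total step count: 5. Longest linear sequence: 5 steps (1 → 2 → 4 → 6 → 8 → 11).

The three steps most likely to fail:

Step 4 is the most likely to fail. A non-activated chalcone is a reluctant partner for organocatalytic oxa-Michael addition, so the enantiomeric excess may be modest. Some closure through the 2'-OH would give the 8-geranyl isomer. The sense of induction also has to be confirmed on a desilylated aliquot of 7, with the quinine-derived pseudo-enantiomer of the catalyst as the switch.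

Fallback: regiochemistry is fixed by protecting groups and the absolute configuration by an asymmetric epoxidation; it sets out from 6 and comes back to the route at 11.
- The unhindered 6'-OH of 6 is silylated (i-Pr3SiCl, imidazole, DMF, 0 °C) to the 6'-O-triisopropylsilyl chalcone F1.
- The remaining chelated 2'-OH is capped (NaH, MOMCl, THF, 0 °C; an aprotic chalcone phenoxide does not cyclise) to give the fully protected chalcone F2.
- Nucleophilic epoxidation of the enone alone (poly-L-leucine, urea–H2O2, DBU, THF; Juliá–Colonna) gives the (αR,βS)-epoxy ketone F3.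
- Bu4NF/AcOH frees the phenol epoxide F4. A trace of camphorsulfonic acid in CH2Cl2 then opens the benzylic C–O bond 6-endo with inversion to the (2R,3R)-tris-MOM dihydroflavonol F5.
- HCl in MeOH, as in the second stage of step 5, gives 11.

Step 2 is the second risk. O-geranylation and double alkylation compete with the wanted C-alkylation, and the mono-ether 2 is a weaker carbon nucleophile than the free triol.

Fallback: the order of bond formation is reversed; it sets out from 1 (with 3) and comes back at 4. Compound 1 is C-geranylated first (3, DBU, THF, or aqueous KOH at 0 °C), a known type of acylphloroglucinol alkylation, to give 3-geranylphloracetophenone F6. F6 is then mono-protected at the non-chelated 4-OH (MOMCl, 1 equiv, i-Pr2NEt) to give 4.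

Step 5 is the third risk. DMDO may touch the geranyl alkenes, and the acid stage may add a phenol across the proximal geranyl double bond.

Fallback: the oxidation is done before any isolated alkene is present and the geranyl group is attached afterwards by cross-coupling; it sets out from 2 and comes back at 10.
- Compound 2 is condensed with 5 (KOH, EtOH) to the ring-A-symmetric chalcone F7.
- F7 is cyclised and silylated under the conditions of step 4 to the (2S)-bis(triethylsilyl) enol ether F8; there is no regiochemical question because both ortho hydroxyls are equivalent.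
- DMDO at −78 °C, then citric acid in MeOH at 0 °C, gives the (2R,3R)-7,4'-bis-MOM dihydroflavonol F9 with its MOM groups intact.
- Iodination ortho to the free, chelated 5-OH (BnMe3N·ICl2, CaCO3, CH2Cl2/MeOH, rt) gives the 6-iodide F10.
- Stille coupling with tributyl(geranyl)stannane F11 (made from 3 and Bu3SnLi), catalysed by Pd2(dba)3 (zerovalent palladium) and AsPh3 in DMF at 60 °C, gives 10.
- 10 is unmasked by the acid stage of step 5.

**Further compounds**

F1 | step 4 | (2E)-1-{3-geranyl-2-hydroxy-4-(methoxymethoxy)-6-[tri(propan-2-yl)silyloxy]phenyl}-3-[4-(methoxymethoxy)phenyl]prop-2-en-1-one | CC(C)=CCC/C(C)=C/Cc1c(OCOC)cc(O[Si](C(C)C)(C(C)C)C(C)C)c(C(=O)/C=C/c2ccc(OCOC)cc2)c1O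
F2 | step 4 | (2E)-1-{3-geranyl-2,4-bis(methoxymethoxy)-6-[tri(propan-2-yl)silyloxy]phenyl}-3-[4-(methoxymethoxy)phenyl]prop-2-en-1-one | CC(C)=CCC/C(C)=C/Cc1c(OCOC)cc(O[Si](C(C)C)(C(C)C)C(C)C)c(C(=O)/C=C/c2ccc(OCOC)cc2)c1OCOC
F3 | step 4 | {3-geranyl-2,4-bis(methoxymethoxy)-6-[tri(propan-2-yl)silyloxy]phenyl}{(2R,3S)-3-[4-(methoxymethoxy)phenyl]oxiran-2-yl}methanone | CC(C)=CCC/C(C)=C/Cc1c(OCOC)cc(O[Si](C(C)C)(C(C)C)C(C)C)c(C(=O)[C@@H]2O[C@H]2c3ccc(OCOC)cc3)c1OCOC
F4 | step 4 | [3-geranyl-6-hydroxy-2,4-bis(methoxymethoxy)phenyl]{(2R,3S)-3-[4-(methoxymethoxy)phenyl]oxiran-2-yl}methanone | CC(C)=CCC/C(C)=C/Cc1c(OCOC)cc(O)c(C(=O)[C@@H]2O[C@H]2c3ccc(OCOC)cc3)c1OCOC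
F5 | step 4 | (2R,3R)-6-geranyl-3-hydroxy-5,7-bis(methoxymethoxy)-2-[4-(methoxymethoxy)phenyl]-2,3-dihydro-4H-chromen-4-one | CC(C)=CCC/C(C)=C/Cc1c(OCOC)cc2c(c1OCOC)C(=O)[C@H](O)[C@@H](c1ccc(OCOC)cc1)O2
F6 | step 2 | 1-{3-[(2E)-3,7-dimethylocta-2,6-dien-1-yl]-2,4,6-trihydroxyphenyl}ethanone | CC(C)=CCC/C(C)=C/Cc1c(O)cc(O)c(C(C)=O)c1O
F7 | step 5 | (2E)-1-[2,6-dihydroxy-4-(methoxymethoxy)phenyl]-3-[4-(methoxymethoxy)phenyl]prop-2-en-1-one | COCOc1cc(O)c(C(=O)/C=C/c2ccc(OCOC)cc2)c(O)c1
F8 | step 5 | (2S)-7-(methoxymethoxy)-2-[4-(methoxymethoxy)phenyl]-4,5-bis(triethylsilyloxy)-2H-chromene | COCOc1cc2c(c(O[Si](CC)(CC)CC)c1)C(O[Si](CC)(CC)CC)=C[C@@H](c1ccc(OCOC)cc1)O2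
F9 | step 5 | (2R,3R)-3,5-dihydroxy-7-(methoxymethoxy)-2-[4-(methoxymethoxy)phenyl]-2,3-dihydro-4H-chromen-4-one | COCOc1cc2c(c(O)c1)C(=O)[C@H](O)[C@@H](c1ccc(OCOC)cc1)O2
F10 | step 5 | (2R,3R)-3,5-dihydroxy-6-iodo-7-(methoxymethoxy)-2-[4-(methoxymethoxy)phenyl]-2,3-dihydro-4H-chromen-4-one | COCOc1cc2c(c(O)c1I)C(=O)[C@H](O)[C@@H](c1ccc(OCOC)cc1)O2
F11 | step 5 | tributyl[(2E)-3,7-dimethylocta-2,6-dien-1-yl]stannane | CC(C)=CCC/C(C)=C/C[Sn](CCCC)(CCCC)CCCC
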